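The dihydropyranone ring B is disconnected in a [3+3] sense into a tigloyl unit and the enol edge C4a/C8a–O1 of phloroglucinol-derived ring A. In the key step, (S)-5,7-dihydroxy-4-propylchroman-2-one is C-acylated with tigloyl chloride and the ortho-hydroxy enone is closed at once by quinine-catalysed oxa-Michael addition, which forms C4–C4a and O1–C2 and sets the cis C2/C3 pair. The step exploits the 1,3-dioxygenated ring A: the hexanoic acid chain is tied as a temporary lactone to the future C5 oxygen, so only the C8a oxygen can close ring B. Reductive alkylation with a verbenone-derived cyclobutane aldehyde, lactone opening and dearomatising prenylation at C8 finish the synthesis.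

Key step: step 8

Numbering remark: target atoms are numbered as a chromanone (ring B: O1, C2, C3, C4; ring A: C4a, C5, C6, C7, C8, C8a); lactones 13–15 are named as pyrano[2,3-f]chromenes (lactone ring O1–C4, benzene C4a, C5, C6, C6a, C10a, C10b, chromanone ring O7–C10).

Assumption: in step 11 the sense of induction of the chiral diphosphine at C8 cannot be predicted with confidence for this nucleophile; the (R,R) ligand is written, the antipodal ligand is used if the first run shows the C8 epimer to predominate, and the two C8 epimers are diastereomers that can be separated.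

Step 1
Reactants: 1 (1R,5R)-(+)-verbenone
Product: 2 (1R,3S)-3-acetyl-2,2-dimethylcyclobutane-1-carboxylic acid (cis-pinononic acid)
Conditions: RuCl3·xH2O (2 mol%), NaIO4 (4.2 equiv), CCl4/MeCN/H2O, rt
Reagents that add atoms: sodium periodate, [Na+].[O-]I(=O)(=O)=O; water, O
Why: Catalytic RuO4 (RuCl3/NaIO4) cleaves the enone C3=C4 bond of the bicyclo[3.1.1]heptenone with loss of C3 as CO2 (oxidative alkene cleavage), which opens the six-membered ring but leaves the cyclobutane intact, so both ring stereocentres of 1 are carried unchanged into the cis-1,3-disubstituted cyclobutane 2.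

Step 2
Reactants: 2 cis-pinononic acid
Product: 3 methyl (1R,3S)-3-acetyl-2,2-dimethylcyclobutane-1-carboxylate
Conditions: MeI, KHCO3, DMF, rt
Reagents that add atoms: iodomethane, CI
Why: SN2 O-methylation of the potassium carboxylate; bicarbonate at room temperature is too weak to enolise the ketone, so the cis relationship is kept.

Step 3
Reactants: 3 methyl (1R,3S)-3-acetyl-2,2-dimethylcyclobutane-1-carboxylate
Product: 4 methyl (1R,3R)-2,2-dimethyl-3-(prop-1-en-2-yl)cyclobutane-1-carboxylate
Conditions: Ph3PCH3Br, KOtBu (slight deficit), THF, 0 °C → rt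
Reagents that add atoms: methyltriphenylphosphonium bromide, C[P+](c1ccccc1)(c1ccccc1)c1ccccc1.[Br-]
Why: Wittig methylenation of the methyl ketone in the presence of the less electrophilic ester; the ylide is used without excess base at 0 °C, and enolisation toward the four-membered ring (an exocyclic enolate) is slow, so C3 should not epimerise.

Step 4
Reactants: 4 methyl (1R,3R)-2,2-dimethyl-3-(prop-1-en-2-yl)cyclobutane-1-carboxylate
Product: 5 (1R,3R)-2,2-dimethyl-3-(prop-1-en-2-yl)cyclobutane-1-carbaldehyde
Conditions: i-Bu2AlH (1.05 equiv), CH2Cl2, −78 °C; MeOH, then aqueous potassium sodium tartrate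
Reagents that add atoms: none
Why: Partial reduction of the ester by i-Bu2AlH, in which the tetrahedral aluminium hemiacetal is stable at −78 °C and gives the aldehyde only on quench; no stereocentre is involved and the aldehyde is used at once to avoid α-epimerisation.

Step 5
Reactants: 6 3,5-dimethoxyphenol; 7 (E)-hex-2-enal
Product: 8 (4S)-5,7-dimethoxy-4-propylchroman-2-ol (lactol, both C2 epimers)
Conditions: (R)-2-[diphenyl(trimethylsilyloxy)methyl]pyrrolidine (20 mol%), PhCO2H (20 mol%), toluene, 0 °C → rt
Reagents that add atoms: none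
Why: Iminium-ion catalysed Friedel–Crafts conjugate addition followed by hemiacetalisation: the carbon ortho to the phenol OH attacks C-β of the (E)-iminium ion of 7 from the face opposite the CPh2OSiMe3 group of the (R)-catalyst, which sets C4 as S, and the phenol OH then traps the aldehyde as the lactol.

Step 6
Reactants: 8 (4S)-5,7-dimethoxy-4-propylchroman-2-ol
Product: 9 (4S)-5,7-dimethoxy-4-propylchroman-2-one
Conditions: TEMPO (10 mol%), PhI(OAc)2, CH2Cl2, rt
Reagents that add atoms: none
Why: Oxoammonium (TEMPO/PhI(OAc)2) oxidation of the lactol to the lactone; the aryl methyl ethers and the benzylic stereocentre are not affected.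

Step 7
Reactants: 9 (4S)-5,7-dimethoxy-4-propylchroman-2-one
Product: 10 (4S)-5,7-dihydroxy-4-propylchroman-2-one
Conditions: BBr3, CH2Cl2, −78 → 0 °C; then H2O
Reagents that add atoms: none
Why: Lewis-acid cleavage of both aryl methyl ethers by BBr3 at low temperature; the lactone re-closes on acidic work-up and C4 keeps its configuration.

Step 8
Reactants: 10 (4S)-5,7-dihydroxy-4-propylchroman-2-one; 11 tigloyl chloride
Product: 13 (4S,8R,9S)-5-hydroxy-8,9-dimethyl-4-propyl-3,4,8,9-tetrahydro-2H,10H-pyrano[2,3-f]chromene-2,10-dione, via 8-tigloyl phenol 12 (not isolated)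
Conditions: 11 (1.2 equiv), AlCl3 (4 equiv), (CH2Cl)2, 0 → 50 °C; cold 1 M HCl quench, extraction, solvent switch without purification; (−)-quinine (0.2 equiv), PhCl, 15 °C
Reagents that add atoms: none
Why: AlCl3 generates the tigloyl acylium ion, which attacks the aluminium phenolate of 10 at C8 of the lactone numbering (the future C4a; ortho to the 7-OH and para to the 5-OH, the position acylated in 5,7-dihydroxy-4-alkylcoumarins) to give the chelated ortho-hydroxyaryl enone 12 and with it the C4–C4a bond (Friedel–Crafts acylation). After the acid quench, quinine deprotonates the 7-OH and the chiral ion pair undergoes a 6-endo-trig oxa-Michael addition to the enone β-carbon, which forms the O1–C2 bond and closes ring B; the closest known reaction is the quinine-catalysed intramolecular oxa-Michael addition of 7-hydroxy-8-tigloylcoumarins. C2 (R) is set under catalyst control by the enone face that the quininium-bound phenoxide attacks, and C3 (S) by kinetic protonation of the resulting enol anti to the new C2 methyl group, which gives the cis pair before equilibration to trans can occur. The step needs site selectivity (C8 over C6), oxygen selectivity, and enantio- and cis-selectivity. The first rests on the para-hydroxyl activation and chelation noted above; the second is secured by the lactone, since the only other oxygen flanking the new ketone is the acylated lactone oxygen; the last two come from the catalyst and from a cold cyclisation in a non-polar solvent, and the remote C4 centre is not expected to override the catalyst.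

Step 9
Reactants: 13 (4S,8R,9S)-5-hydroxy-8,9-dimethyl-4-propyl-3,4,8,9-tetrahydro-2H,10H-pyrano[2,3-f]chromene-2,10-dione; 5 (1R,3R)-2,2-dimethyl-3-(prop-1-en-2-yl)cyclobutane-1-carbaldehyde
Product: 15 (4S,8R,9S)-6-{[(1S,3R)-2,2-dimethyl-3-(prop-1-en-2-yl)cyclobutyl]methyl}-5-hydroxy-8,9-dimethyl-4-propyl-3,4,8,9-tetrahydro-2H,10H-pyrano[2,3-f]chromene-2,10-dione, via ortho-quinone methide 14 (not isolated)
Conditions: 5 (1.5 equiv), diethyl 2,6-dimethyl-1,4-dihydropyridine-3,5-dicarboxylate (Hantzsch ester, 1.3 equiv), L-proline (20 mol%), CH2Cl2/EtOH, 40 °C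
Reagents that add atoms: none
Why: Three-component reductive alkylation: amine-catalysed Knoevenagel-type condensation of the vinylogous-acid phenol at C6, its only free ring carbon, with aldehyde 5 gives ortho-quinone methide 14, which accepts a hydride from the Hantzsch ester at the exocyclic carbon and rearomatises; no new stereocentre is formed and the cyclobutane centres come unchanged from 5.

Step 10
Reactants: 15 (4S,8R,9S)-6-{[(1S,3R)-2,2-dimethyl-3-(prop-1-en-2-yl)cyclobutyl]methyl}-5-hydroxy-8,9-dimethyl-4-propyl-3,4,8,9-tetrahydro-2H,10H-pyrano[2,3-f]chromene-2,10-dione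
Product: 16 (3S)-3-[(2R,3S)-8-{[(1S,3R)-2,2-dimethyl-3-(prop-1-en-2-yl)cyclobutyl]methyl}-5,7-dihydroxy-2,3-dimethyl-4-oxo-3,4-dihydro-2H-chromen-6-yl]hexanoic acid
Conditions: LiOH (3 equiv), THF/H2O, 0 °C; then 0.5 M HCl to pH 4 at 0 °C
Reagents that add atoms: lithium hydroxide, [Li+].[OH-]
Why: Saponification of the aryl lactone at 0 °C; under base the substrate is a phenoxide conjugated with the C10 ketone (a vinylogous carboxylate), which lowers the acidity of H-9 and disfavours retro-oxa-Michael opening, so the cis-dimethyl pair should survive the short exposure.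

Step 11
Reactants: 16 (3S)-3-[(2R,3S)-8-{[(1S,3R)-2,2-dimethyl-3-(prop-1-en-2-yl)cyclobutyl]methyl}-5,7-dihydroxy-2,3-dimethyl-4-oxo-3,4-dihydro-2H-chromen-6-yl]hexanoic acid; 17 prenyl acetate
Product: 18 (3S)-3-[(2R,3S,8R)-8-{[(1S,3R)-2,2-dimethyl-3-(prop-1-en-2-yl)cyclobutyl]methyl}-5-hydroxy-2,3-dimethyl-8-(3-methylbut-2-en-1-yl)-4,7-dioxo-3,4,7,8-tetrahydro-2H-chromen-6-yl]hexanoic acid (target)
Conditions: 17 (1.2 equiv), Pd2(dba)3·CHCl3 (2.5 mol%), (R,R)-N,N'-bis[2-(diphenylphosphino)benzoyl]cyclohexane-1,2-diamine (7.5 mol%), Et3N (2.2 equiv), CH2Cl2, 0 °C → rt; pH 4 buffer work-up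
Reagents that add atoms: none
Why: Tsuji–Trost allylic alkylation used as a dearomatisation of an alkylated acylphloroglucinol: the 7-phenoxide (para to the C4 ketone) attacks the unsubstituted terminus of the π-prenyl palladium complex through C8, O-prenylation of phenol or carboxylate being reversible under palladium catalysis while C-prenylation gives the stabilised enolised β-triketone of the target; C8 is preferred over C6, whose attack would place a quaternary carbon next to the branched side chain, and the face of C8 is chosen by the chiral ligand, which sets C8 as R.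

Compound list
1 | (1R,5R)-(+)-verbenone, (1R,5R)-4,6,6-trimethylbicyclo[3.1.1]hept-3-en-2-one | CC1=CC(=O)[C@@H]2C[C@H]1C2(C)C | starting material
2 | (1R,3S)-3-acetyl-2,2-dimethylcyclobutane-1-carboxylic acid (cis-pinononic acid) | CC(=O)[C@H]1C[C@@H](C(=O)O)C1(C)C | intermediate
3 | methyl (1R,3S)-3-acetyl-2,2-dimethylcyclobutane-1-carboxylate | CC(=O)[C@H]1C[C@@H](C(=O)OC)C1(C)C | intermediate
4 | methyl (1R,3R)-2,2-dimethyl-3-(prop-1-en-2-yl)cyclobutane-1-carboxylate | C=C(C)[C@H]1C[C@@H](C(=O)OC)C1(C)C | intermediate
5 | (1R,3R)-2,2-dimethyl-3-(prop-1-en-2-yl)cyclobutane-1-carbaldehyde | C=C(C)[C@H]1C[C@@H](C=O)C1(C)C | intermediate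
6 | 3,5-dimethoxyphenol | COc1cc(O)cc(OC)c1 | starting material
7 | (E)-hex-2-enal | CCC/C=C/C=O | starting material
8 | (4S)-5,7-dimethoxy-4-propylchroman-2-ol (lactol, both C2 epimers) | CCC[C@H]1CC(O)Oc2cc(OC)cc(OC)c21 | intermediate
9 | (4S)-5,7-dimethoxy-4-propylchroman-2-one | CCC[C@H]1CC(=O)Oc2cc(OC)cc(OC)c21 | intermediate
10 | (4S)-5,7-dihydroxy-4-propylchroman-2-one | CCC[C@H]1CC(=O)Oc2cc(O)cc(O)c21 | intermediate
11 | tigloyl chloride, (E)-2-methylbut-2-enoyl chloride | C/C=C(\C)C(=O)Cl | starting material
12 | (4S)-5,7-dihydroxy-8-[(E)-2-methylbut-2-enoyl]-4-propylchroman-2-one (8-tigloyl phenol) | CCC[C@H]1CC(=O)Oc2c(C(=O)/C(C)=C/C)c(O)cc(O)c21 | intermediate (not isolated)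
13 | (4S,8R,9S)-5-hydroxy-8,9-dimethyl-4-propyl-3,4,8,9-tetrahydro-2H,10H-pyrano[2,3-f]chromene-2,10-dione | CCC[C@H]1CC(=O)Oc2c1c(O)cc3c2C(=O)[C@@H](C)[C@@H](C)O3 | intermediate
14 | ortho-quinone methide: 13 with C5 as a ketone and C6 carrying the exocyclic =CH–[(1S,3R)-2,2-dimethyl-3-(prop-1-en-2-yl)cyclobutyl] group (alkene geometry not fixed) | CCC[C@H]1CC(=O)OC2=C1C(=O)C(=C[C@@H]4C[C@H](C(C)=C)C4(C)C)C3=C2C(=O)[C@@H](C)[C@@H](C)O3 | intermediate (not isolated)
15 | (4S,8R,9S)-6-{[(1S,3R)-2,2-dimethyl-3-(prop-1-en-2-yl)cyclobutyl]methyl}-5-hydroxy-8,9-dimethyl-4-propyl-3,4,8,9-tetrahydro-2H,10H-pyrano[2,3-f]chromene-2,10-dione | CCC[C@H]1CC(=O)Oc2c1c(O)c(C[C@@H]4C[C@H](C(C)=C)C4(C)C)c3c2C(=O)[C@@H](C)[C@@H](C)O3 | intermediate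
16 | (3S)-3-[(2R,3S)-8-{[(1S,3R)-2,2-dimethyl-3-(prop-1-en-2-yl)cyclobutyl]methyl}-5,7-dihydroxy-2,3-dimethyl-4-oxo-3,4-dihydro-2H-chromen-6-yl]hexanoic acid | CCC[C@@H](CC(=O)O)c1c(O)c(C[C@@H]3C[C@H](C(C)=C)C3(C)C)c2O[C@H](C)[C@H](C)C(=O)c2c1O | intermediate
17 | prenyl acetate, 3-methylbut-2-en-1-yl acetate | CC(C)=CCOC(C)=O | starting material
18 | (3S)-3-[(2R,3S,8R)-8-{[(1S,3R)-2,2-dimethyl-3-(prop-1-en-2-yl)cyclobutyl]methyl}-5-hydroxy-2,3-dimethyl-8-(3-methylbut-2-en-1-yl)-4,7-dioxo-3,4,7,8-tetrahydro-2H-chromen-6-yl]hexanoic acid | C=C(C)[C@H]1C[C@@H](C[C@@]2(CC=C(C)C)C(=O)C([C@@H](CCC)CC(=O)O)=C(O)C3=C2O[C@H](C)[C@H](C)C3=O)C1(C)C | target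

Total step count: 11. Longest linear sequence: 7 steps (steps 5–11 from 6 and 7; the branch from 1, steps 1–4 followed by 9–11, is equally long).

Steps most likely to fail

Step 8. The acylation may take place at C6 in competition with C8, and ring closure may occur without the catalyst (on the Lewis acid or during work-up), which would erode enantio- and cis-selectivity. The fallback sets out from 12, isolated after the acylation stage and freed from any 6-acyl isomer by chromatography, and returns at 13. Compound 12 is cyclised oxidatively (catalytic I2, DMSO, 110 °C) to the chromone (4S)-5-hydroxy-8,9-dimethyl-4-propyl-3,4-dihydro-2H,10H-pyrano[2,3-f]chromene-2,10-dione F1, in which ring B carries no stereocentre. Enantioselective hydrogenation (Ru(cod)(2-methylallyl)2 with a chiral N-heterocyclic carbene generated from its imidazolinium tetrafluoroborate and KOtBu, H2) should add hydrogen to one face of the pyranone and give the cis-8,9-dimethyl chromanol F2, so that the cis relationship comes from syn addition and not from kinetic protonation. Dess–Martin oxidation of the benzylic alcohol then gives 13.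

Step 11. Alkylation may occur at oxygen or at C6 instead of C8, the facial selectivity at C8 may be poor, and the base used in steps 10 and 11 may epimerise C3. The fallback sets out from lactone 15 (step 10 is omitted) and returns at 18. The 5-hydroxyl of 15 is alkylated with 3-chloro-3-methylbut-1-yne (DBU, catalytic CuCl2, MeCN, 0 °C) to the 1,1-dimethylpropargyl ether F3, and semi-hydrogenation (H2, Pd/CaCO3 poisoned with Pb(OAc)2, quinoline) gives the 1,1-dimethylallyl ether F4. Heating in toluene (80–100 °C) should trigger the aromatic Claisen rearrangement, a [3,3] shift that can deliver the allyl terminus only to C6 because the other ortho carbon is the ring-fusion carbon C4a. This gives the dienone enol lactone F5 with a linear prenyl group, as two C6 epimers that are separated. Hydrolysis of the labile enol lactone (NaHCO3, THF/H2O) then gives 18 without strong base.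

Step 9. Condensation with the hindered α-branched aldehyde may be slow, the aldehyde α-carbon may epimerise under amine catalysis, and the quinone methide may be trapped by a second molecule of phenol. The fallback sets out from 13 and from ester 4 and returns at 15. Compound 13 is iodinated at C6 (N-iodosuccinimide, catalytic TsOH, MeCN) to the aryl iodide F6. Ester 4 is reduced (LiAlH4, Et2O, 0 °C) to the alcohol [(1R,3R)-2,2-dimethyl-3-(prop-1-en-2-yl)cyclobutyl]methanol F7, which is converted (I2, PPh3, imidazole) into the iodide (1R,3R)-1-(iodomethyl)-2,2-dimethyl-3-(prop-1-en-2-yl)cyclobutane F8, and zinc insertion (Zn dust, LiCl, THF) gives the alkylzinc iodide F9. Negishi coupling of F9 with F6 (Pd(OAc)2, SPhos, THF, phenol deprotonated beforehand with NaH) forms the aryl–CH2 bond of 15 with no epimerisable aldehyde in play.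

Further compounds
F1 | step 8 | (4S)-5-hydroxy-8,9-dimethyl-4-propyl-3,4-dihydro-2H,10H-pyrano[2,3-f]chromene-2,10-dione (chromone) | CCC[C@H]1CC(=O)Oc2c1c(O)cc3oc(C)c(C)c(=O)c23
F2 | step 8 | chromanol: 13 with the C10 ketone reduced to the secondary alcohol, cis-8,9-dimethyl, C10 configuration not controlled | CCC[C@H]1CC(=O)Oc2c1c(O)cc3c2C(O)[C@@H](C)[C@@H](C)O3
F3 | step 11 | 5-O-(2-methylbut-3-yn-2-yl) ether of 15 | CCC[C@H]1CC(=O)Oc2c1c(OC(C)(C)C#C)c(C[C@@H]4C[C@H](C(C)=C)C4(C)C)c3c2C(=O)[C@@H](C)[C@@H](C)O3
F4 | step 11 | 5-O-(2-methylbut-3-en-2-yl) ether of 15 | CCC[C@H]1CC(=O)Oc2c1c(OC(C)(C)C=C)c(C[C@@H]4C[C@H](C(C)=C)C4(C)C)c3c2C(=O)[C@@H](C)[C@@H](C)O3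
F5 | step 11 | enol lactone of 18 (side-chain carboxyl closed onto the C5 enol oxygen), the 6,6-disubstituted dienone from the Claisen rearrangement, desired epimer at the quaternary carbon | CCC[C@H]1CC(=O)OC2=C1C(=O)[C@](CC=C(C)C)(C[C@@H]4C[C@H](C(C)=C)C4(C)C)C3=C2C(=O)[C@@H](C)[C@@H](C)O3
F6 | step 9 | (4S,8R,9S)-5-hydroxy-6-iodo-8,9-dimethyl-4-propyl-3,4,8,9-tetrahydro-2H,10H-pyrano[2,3-f]chromene-2,10-dione | CCC[C@H]1CC(=O)Oc2c1c(O)c(I)c3c2C(=O)[C@@H](C)[C@@H](C)O3
F7 | step 9 | [(1R,3R)-2,2-dimethyl-3-(prop-1-en-2-yl)cyclobutyl]methanol | C=C(C)[C@H]1C[C@@H](CO)C1(C)C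
F8 | step 9 | (1R,3R)-1-(iodomethyl)-2,2-dimethyl-3-(prop-1-en-2-yl)cyclobutane | C=C(C)[C@H]1C[C@@H](CI)C1(C)C
F9 | step 9 | {[(1R,3R)-2,2-dimethyl-3-(prop-1-en-2-yl)cyclobutyl]methyl}zinc iodide | C=C(C)[C@H]1C[C@@H](C[Zn]I)C1(C)C
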